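If Xa is left over in this flask when the hour ends, the clock may have run short, Ul or the catalyst may have failed, or the balance may have come level, and I want to tell which beforehand.

    Xa + Uv ⇌ Jy (K1 = 32.2 L mol⁻¹, k1 = 53.5 L mol⁻¹ s⁻¹)
    Ul + Ly ⇌ Uv (K2 = 12.2 L mol⁻¹, k2 = 215 L mol⁻¹ s⁻¹)
    Ul ⇌ Ju (K3 = 0.64, k3 = 0.00335 s⁻¹)
    Jy ⇌ Ly + Gy (K4 = 0.014 M, k4 = 6.26 s⁻¹)

Xa 12 mM; Ul 1.30 equiv; Ly 2.5 mol%; time 1.0 h

* at 1.0 h, what has stopped the reaction, if anything has (Ul has run out first / it is still moving / all of Xa has reacted / forward and back rates have come level / no working catalyst is left)
* Gy at 1.0 h, in percent of the Xa charged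

- the reaction counts as stopped when no species that holds the Xa changes by six tenths of a point or more over the second half of the time
- run time (flask): 1.0 h

Two numbers seem not to go together. Ul binds Ly so fast that this forward step by itself has a half-life of 0.18 min on Ul, far shorter than the hour, and Jy releases Gy with a rate constant of 6.26 s⁻¹; yet the yield of Gy that I reckon below stays small.

Adding the steps cancels the catalyst, so Xa + Ul ⇌ Gy has the product of the constants of the catalyst steps as its constant. Ul also passes to Ju with a forward half-life of 0.057 h, shorter than the hour, so I share the Ul pool between the two by their constant: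

overall constant = 5.50 L mol⁻¹

free Ul = charge / (1 + K3) = 9.51 mM

product of the two = 0.0523

That product is the level ratio, the Gy over Xa at which forward and back rates match; the field calls such a constant, with one partner folded in, a conditional constant. It gives a yield of ratio / (1 + ratio), 4.97%. That Gy took its Ul from the pool, so a second pass gives:

free Ul = 9.15 mM, ratio = 0.0503, yield = 4.79%

So the contradiction clears: speed tells how soon the flask comes level, and the ratio, far below one, tells how far it gets. I commit to a level balance.

The forecast says forward and back rates have come level at 4.8%, holding that “The catalytic cycle turns over fast enough to get there within minutes”.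

The simulation gives forward and back rates have come level, with 4.78%.

In this flask the cycle through Ly reached half of its conversion at 0.258 min, earlier than the 1.34 min by which half of the turnover of Ul to Ju was done. Between 0.100 h and 1.00 h in this flask, Gy eased from 4.98% to 4.78% while Ul went from 60.2% to 58.6% of its charge.

In the neighbour flask with 5.20 equiv of Ul, the two passes give a level ratio of 0.202 and a yield of 16.8%. The computed neighbour gives 16.8%.

The constants are made up; the result is computed.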